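**Assumption:** the ylide from (1R,4R,5R)-isothiocineole is taken to add to the o-quinone methide with the facial sense it shows toward aldehydes, giving the (2S) dihydrobenzofuran; if the sense is opposite, the enantiomeric sulfide (from (S)-limonene) is used in the same way.

## Retrosynthetic overview

1. Target ⇐ BCl3 removal of the 5-O-methyl and 3'-O-isopropyl groups from the assembled (2R,3R)-dihydroflavonol.
2. Pyranone C ring ⇐ ring expansion: enolate hydroxylation of a (2S)-2-aryl-2,3-dihydrobenzofuran-3-carbaldehyde, then α-ketol 1,2-shift of C2 from the carbinol carbon to the formyl carbon (furan → pyranone, sets C3).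
3. Dihydrofuran ring ⇐ formal [4+1] annulation of an A-ring o-quinone methide (from a phenolic Mannich base of 2,2-dimethoxyacetaldehyde) with a chiral benzylsulfonium ylide (sets C2).
4. A ring ⇐ resorcinol (O-methylation, C–H borylation/oxidation, ortho-C-prenylation); B ring ⇐ catechol (O-isopropylation, para-bromination, O-methylation, hydroxymethylation).
5. Ring order: both benzene rings are bought; the O-heterocycle is first made five-membered, then expanded to the six-membered C ring.

## Route

Step 1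
Reactants: 1 resorcinol
Product: 2 1,3-dimethoxybenzene
Conditions: MeI (2.5 equiv), K2CO3, acetone, reflux
Reagents that add atoms: iodomethane, CI
Why: Williamson O-methylation of both phenols; no stereocentre.

Step 2
Reactants: 2 1,3-dimethoxybenzene
Product: 4 3,5-dimethoxyphenol, via aryl pinacol boronate 3 (not isolated)
Conditions: [Ir(cod)OMe]2 (1 mol%), dtbpy (2 mol%), B2pin2 (1.0 equiv), THF, 80 °C; then Oxone, acetone/H2O, rt
Reagents that add atoms: bis(pinacolato)diboron, CC1(C)OB(OC1(C)C)B1OC(C)(C)C(C)(C)O1 (Bpin of 3); potassium peroxymonosulfate (Oxone), [K+].[O-]S(=O)(=O)OO (phenol O of 4)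
Why: Sterically governed Ir-catalysed C–H borylation goes to C5, the only C–H not ortho to a methoxy group, and the boronate is oxidised in the same flask (one-pot borylation/oxidation).

Step 3
Reactants: 4 3,5-dimethoxyphenol; 5 prenyl bromide (1-bromo-3-methylbut-2-ene)
Product: 6 3,5-dimethoxy-2-(3-methylbut-2-en-1-yl)phenol
Conditions: NaH (1.05 equiv), toluene, 0 °C; then 5 (1.0 equiv), rt
Reagents that add atoms: none
Why: Ortho-C-alkylation of a sodium phenoxide in a non-polar solvent (tight ion pair; both ortho carbons are equivalent), which leaves the single OH, next to the prenyl group, as the future ring oxygen.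

Step 4
Reactants: 6 3,5-dimethoxy-2-(3-methylbut-2-en-1-yl)phenol; 7 2,2-dimethoxyacetaldehyde
Product: 8 2-[2,2-dimethoxy-1-(morpholin-4-yl)ethyl]-3,5-dimethoxy-6-(3-methylbut-2-en-1-yl)phenol (racemic)
Conditions: morpholine (1.1 equiv), 7 (60% aq., 1.2 equiv), EtOH, 50 °C
Reagents that add atoms: morpholine, C1COCCN1
Why: Phenolic Mannich (Betti-type) reaction, the hydrogen-bonded iminium being delivered to the only free ortho carbon; the new stereocentre is racemic and is erased in step 10.

Step 5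
Reactants: 9 catechol
Product: 10 2-(propan-2-yloxy)phenol
Conditions: 2-bromopropane (1.0 equiv), K2CO3, DMF, 60 °C (catechol in excess)
Reagents that add atoms: 2-bromopropane, CC(C)Br
Why: Williamson mono-etherification that installs the isopropyl protecting group; no stereocentre.

Step 6
Reactants: 10 2-(propan-2-yloxy)phenol
Product: 11 4-bromo-2-(propan-2-yloxy)phenol
Conditions: NBS (1.0 equiv), MeCN, 0 °C
Reagents that add atoms: N-bromosuccinimide, O=C1CCC(=O)N1Br
Why: Electrophilic aromatic bromination para to the free OH, which is a stronger director than the isopropoxy group.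

Step 7
Reactants: 11 4-bromo-2-(propan-2-yloxy)phenol
Product: 12 4-bromo-1-methoxy-2-(propan-2-yloxy)benzene
Conditions: MeI, K2CO3, acetone, reflux
Reagents that add atoms: iodomethane, CI
Why: Williamson O-methylation; the methoxy group now sits para to bromine (isovanillin pattern).

Step 8
Reactants: 12 4-bromo-1-methoxy-2-(propan-2-yloxy)benzene; 13 formaldehyde (used as paraformaldehyde)
Product: 15 [4-methoxy-3-(propan-2-yloxy)phenyl]methanol, via aryllithium 14 (not isolated)
Conditions: n-BuLi, THF, −78 °C; then (CH2O)n, −78 °C → rt; aq NH4Cl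
Reagents that add atoms: n-butyllithium, [Li]CCCC (Li of 14)
Why: Bromine–lithium exchange and addition of the aryllithium to formaldehyde (hydroxymethylation).

Step 9
Reactants: 15 [4-methoxy-3-(propan-2-yloxy)phenyl]methanol
Product: 16 (1R,4R,5R)-6-{[4-methoxy-3-(propan-2-yloxy)phenyl]methyl}-4,7,7-trimethyl-6-thiabicyclo[3.2.1]octan-6-ium tetrafluoroborate (benzyl group exo on sulfur)
Conditions: (1R,4R,5R)-isothiocineole (1.1 equiv), HBF4·OEt2 (1.1 equiv), Et2O, 0 °C → rt
Reagents that add atoms: (1R,4R,5R)-isothiocineole, C[C@@H]1CC[C@@H]2C[C@H]1SC2(C)C; tetrafluoroboric acid, [H+].F[B-](F)(F)F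
Why: Acid-promoted S-alkylation of the sulfide by the electron-rich benzylic alcohol (sulfonium salt formation), with alkylation on the exo face giving one diastereomer at sulfur.

Step 10
Reactants: 8 2-[2,2-dimethoxy-1-(morpholin-4-yl)ethyl]-3,5-dimethoxy-6-(3-methylbut-2-en-1-yl)phenol; 16 the sulfonium tetrafluoroborate
Product: 20 (2S,3S)-3-(dimethoxymethyl)-4,6-dimethoxy-2-[4-methoxy-3-(propan-2-yloxy)phenyl]-7-(3-methylbut-2-en-1-yl)-2,3-dihydro-1-benzofuran, via N-methylmorpholinium iodide 17 (not isolated), via o-quinone methide 18 (not isolated), via sulfonium ylide 19 (not isolated)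
Conditions: 8, MeI (1.0 equiv), MeCN, rt; then 16 (1.1 equiv), powdered KOH (2.2 equiv), 0 °C → rt
Reagents that add atoms: iodomethane, CI (N-methyl group of 17)
Why: 1,4-Elimination of the ammonium phenoxide gives the o-quinone methide, the chiral benzylsulfonium ylide adds to its exocyclic carbon and the phenoxide displaces the sulfide (5-exo-tet SN2), a sulfur-ylide formal [4+1] annulation in which the chiral sulfide fixes the ylide face and so C2 as S, with the 2,3-trans product favoured.

Step 11
Reactants: 20 the (2S,3S)-dimethyl acetal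
Product: 21 (2S,3S)-4,6-dimethoxy-2-[4-methoxy-3-(propan-2-yloxy)phenyl]-7-(3-methylbut-2-en-1-yl)-2,3-dihydro-1-benzofuran-3-carbaldehyde
Conditions: TsOH·H2O (10 mol%), acetone/H2O 10:1, rt
Reagents that add atoms: water, O
Why: Acid-catalysed acetal hydrolysis; C2 is untouched and the epimerisable C3 becomes sp2 in step 12, so its configuration is irrelevant.

Step 12
Reactants: 21 the (2S,3S)-3-carbaldehyde
Product: 23 (2R,3R)-3-hydroxy-5,7-dimethoxy-2-[4-methoxy-3-(propan-2-yloxy)phenyl]-8-(3-methylbut-2-en-1-yl)-2,3-dihydro-4H-chromen-4-one, via α-hydroxy aldehyde 22 (not isolated)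
Conditions: KHMDS (1.1 equiv), THF, −78 °C; 2-(benzenesulfonyl)-3-phenyloxaziridine (1.2 equiv), −78 °C; then MgBr2·OEt2 (1.5 equiv), −78 → 0 °C; aq NH4Cl
Reagents that add atoms: 2-(benzenesulfonyl)-3-phenyloxaziridine (Davis reagent), O=S(=O)(N1OC1c1ccccc1)c1ccccc1
Why: Proposed new method: one-pot enolate hydroxylation/ring-expanding α-ketol (acyloin) rearrangement, in which the potassium enolate of 21 is hydroxylated anti to the C2 aryl group to give the alkoxide of 22, Mg2+ holds the alkoxide and aldehyde oxygens syn-periplanar, and the anionic 1,2-shift of the α-aryloxybenzyl carbon C2 (retention at C2) onto the formyl carbon expands the furan to the pyranone and sets C3 trans to C2 as (2R,3R); the shift is driven by conversion of a tertiary alkoxide/aldehyde into a secondary alkoxide/conjugated aryl ketone, and C2 should migrate in preference to the very electron-rich aryl carbon because the shift is alkoxide-driven and only C2 migration gives the conjugated ketone; the closest known reaction type is the base- or Lewis-acid-promoted α-ketol rearrangement of tertiary α-hydroxy aldehydes and the D-homoannulation of 17-hydroxy-20-keto steroids, not shown so far for 3-hydroxy-2,3-dihydrobenzofuran-3-carbaldehydes.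

Step 13
Reactants: 23 the 5-O-methyl-3'-O-isopropyl dihydroflavonol
Product: 24 (2R,3R)-3,5-dihydroxy-2-(3-hydroxy-4-methoxyphenyl)-7-methoxy-8-(3-methylbut-2-en-1-yl)-2,3-dihydro-4H-chromen-4-one (CNP0302743.1)
Conditions: BCl3 (4 equiv), CH2Cl2, −78 → 0 °C; then H2O
Reagents that add atoms: none
Why: BCl3 ether cleavage, in which chelation to the C4 carbonyl directs loss of the peri 5-O-methyl group and the secondary isopropyl ether is cleaved much faster than the 7- and 4'-methyl ethers; the prenyl group has no neighbouring free OH and both stereocentres are untouched.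

## Compound list

1 | resorcinol (benzene-1,3-diol) | Oc1cccc(O)c1 | starting material
2 | 1,3-dimethoxybenzene | COc1cccc(OC)c1 | intermediate
3 | 2-(3,5-dimethoxyphenyl)-4,4,5,5-tetramethyl-1,3,2-dioxaborolane | COc1cc(OC)cc(B2OC(C)(C)C(C)(C)O2)c1 | intermediate (not isolated)
4 | 3,5-dimethoxyphenol | COc1cc(O)cc(OC)c1 | intermediate
5 | prenyl bromide (1-bromo-3-methylbut-2-ene) | CC(C)=CCBr | starting material
6 | 3,5-dimethoxy-2-(3-methylbut-2-en-1-yl)phenol | COc1cc(OC)c(CC=C(C)C)c(O)c1 | intermediate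
7 | 2,2-dimethoxyacetaldehyde | COC(OC)C=O | starting material
8 | 2-[2,2-dimethoxy-1-(morpholin-4-yl)ethyl]-3,5-dimethoxy-6-(3-methylbut-2-en-1-yl)phenol (racemic) | COc1cc(OC)c(C(N2CCOCC2)C(OC)OC)c(O)c1CC=C(C)C | intermediate
9 | catechol (benzene-1,2-diol) | Oc1ccccc1O | starting material
10 | 2-(propan-2-yloxy)phenol | CC(C)Oc1ccccc1O | intermediate
11 | 4-bromo-2-(propan-2-yloxy)phenol | CC(C)Oc1cc(Br)ccc1O | intermediate
12 | 4-bromo-1-methoxy-2-(propan-2-yloxy)benzene | COc1ccc(Br)cc1OC(C)C | intermediate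
13 | formaldehyde (used as paraformaldehyde) | C=O | starting material
14 | [4-methoxy-3-(propan-2-yloxy)phenyl]lithium | [Li]c1ccc(OC)c(OC(C)C)c1 | intermediate (not isolated)
15 | [4-methoxy-3-(propan-2-yloxy)phenyl]methanol | COc1ccc(CO)cc1OC(C)C | intermediate
16 | (1R,4R,5R)-6-{[4-methoxy-3-(propan-2-yloxy)phenyl]methyl}-4,7,7-trimethyl-6-thiabicyclo[3.2.1]octan-6-ium tetrafluoroborate (S-benzyl exo) | C[C@@H]1CC[C@@H]2C[C@H]1[S@@+](Cc3ccc(OC)c(OC(C)C)c3)C2(C)C.F[B-](F)(F)F | intermediate
17 | 4-{1-[2-hydroxy-4,6-dimethoxy-3-(3-methylbut-2-en-1-yl)phenyl]-2,2-dimethoxyethyl}-4-methylmorpholin-4-ium iodide (racemic) | COc1cc(OC)c(C([N+]2(C)CCOCC2)C(OC)OC)c(O)c1CC=C(C)C.[I-] | intermediate (not isolated)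
18 | 6-(2,2-dimethoxyethylidene)-3,5-dimethoxy-2-(3-methylbut-2-en-1-yl)cyclohexa-2,4-dien-1-one (o-quinone methide, alkene geometry not defined) | COC(OC)C=C1C(OC)=CC(OC)=C(CC=C(C)C)C1=O | intermediate (not isolated)
19 | sulfonium ylide of 16 (benzylic carbanion on the exo S-substituent) | C[C@@H]1CC[C@@H]2C[C@H]1[S@@+]([CH-]c3ccc(OC)c(OC(C)C)c3)C2(C)C | intermediate (not isolated)
20 | (2S,3S)-3-(dimethoxymethyl)-4,6-dimethoxy-2-[4-methoxy-3-(propan-2-yloxy)phenyl]-7-(3-methylbut-2-en-1-yl)-2,3-dihydro-1-benzofuran (2,3-trans) | COC(OC)[C@@H]1[C@@H](c2ccc(OC)c(OC(C)C)c2)Oc2c(CC=C(C)C)c(OC)cc(OC)c12 | intermediate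
21 | (2S,3S)-4,6-dimethoxy-2-[4-methoxy-3-(propan-2-yloxy)phenyl]-7-(3-methylbut-2-en-1-yl)-2,3-dihydro-1-benzofuran-3-carbaldehyde | O=C[C@@H]1[C@@H](c2ccc(OC)c(OC(C)C)c2)Oc2c(CC=C(C)C)c(OC)cc(OC)c12 | intermediate
22 | (2R,3S)-3-hydroxy-4,6-dimethoxy-2-[4-methoxy-3-(propan-2-yloxy)phenyl]-7-(3-methylbut-2-en-1-yl)-2,3-dihydro-1-benzofuran-3-carbaldehyde (OH trans to the 2-aryl group; formed as its metal alkoxide) | O=C[C@@]1(O)[C@@H](c2ccc(OC)c(OC(C)C)c2)Oc2c(CC=C(C)C)c(OC)cc(OC)c12 | intermediate (not isolated)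
23 | (2R,3R)-3-hydroxy-5,7-dimethoxy-2-[4-methoxy-3-(propan-2-yloxy)phenyl]-8-(3-methylbut-2-en-1-yl)-2,3-dihydro-4H-chromen-4-one | COc1ccc([C@H]2Oc3c(CC=C(C)C)c(OC)cc(OC)c3C(=O)[C@@H]2O)cc1OC(C)C | intermediate
24 | (2R,3R)-3,5-dihydroxy-2-(3-hydroxy-4-methoxyphenyl)-7-methoxy-8-(3-methylbut-2-en-1-yl)-2,3-dihydro-4H-chromen-4-one | COc1ccc([C@H]2Oc3c(CC=C(C)C)c(OC)cc(O)c3C(=O)[C@@H]2O)cc1O | target

## Step count and risks

Total steps: 13. Longest linear sequence: 9 (steps 5–13; the A-ring branch, steps 1–4 then 10–13, is 8).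

**Step 12 (the proposed new step).** The risks are competing migration of the aryl carbon (giving the 4-hydroxyflavan-3-one), formation of the 2,3-cis isomer if chelation is lost, and hydride transfer between product alkoxide and aldehyde. The fallback uses the established chalcone-epoxide synthesis of dihydroflavonols; it sets out from 6 and 12 and returns at 23. Phenol 6 is protected (MOMCl, i-Pr2NEt) as 1,5-dimethoxy-3-(methoxymethoxy)-2-(3-methylbut-2-en-1-yl)benzene F1. Directed ortho-lithiation between OMOM and OMe (n-BuLi, TMEDA) and acylation with N-methoxy-N-methylacetamide give 1-[4,6-dimethoxy-2-(methoxymethoxy)-3-(3-methylbut-2-en-1-yl)phenyl]ethan-1-one F2. Bromide 12 is formylated (n-BuLi, then DMF) to 4-methoxy-3-(propan-2-yloxy)benzaldehyde F3. Claisen–Schmidt condensation (KOH, EtOH) gives (E)-1-[4,6-dimethoxy-2-(methoxymethoxy)-3-(3-methylbut-2-en-1-yl)phenyl]-3-[4-methoxy-3-(propan-2-yloxy)phenyl]prop-2-en-1-one F4. Juliá–Colonna epoxidation (poly-L-leucine, urea–H2O2, DBU) gives [4,6-dimethoxy-2-(methoxymethoxy)-3-(3-methylbut-2-en-1-yl)phenyl]{(2R,3S)-3-[4-methoxy-3-(propan-2-yloxy)phenyl]oxiran-2-yl}methanone F5. Brief HCl in MeOH/THF removes the MOM group and the freed phenol opens the epoxide 6-endo with inversion at the benzylic carbon to give 23.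

**Step 10 (ylide [4+1] annulation).** The risks are low enantioselectivity or poor reactivity of the bulky chiral semi-stabilised ylide toward the o-quinone methide, and o-quinone methide dimerisation. The fallback replaces reagent control by a racemic annulation plus resolution; it sets out from 15 (with 8) and returns at 20. Alcohol 15 with dimethyl sulfide and HBF4·OEt2 gives {[4-methoxy-3-(propan-2-yloxy)phenyl]methyl}dimethylsulfonium tetrafluoroborate F6. Its ylide (KOH, MeCN) is combined with 8/MeI as in step 10 to give racemic trans-acetal, which is resolved by preparative chiral SFC; the (2R,3R)-enantiomer of 20 F7 is discarded and the (2S,3S) enantiomer is 20.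

**Step 3 (ortho-C-prenylation).** The risks are O-alkylation, para-alkylation between the two methoxy groups and double prenylation. The fallback uses directed ortho-metalation; it sets out from 4 and returns at 6. Phenol 4 with dihydropyran/PPTS gives 2-(3,5-dimethoxyphenoxy)oxane F8. n-BuLi (THF, 0 °C) lithiates between the OTHP and OMe groups, and CuBr·SMe2 followed by 5 gives 2-[3,5-dimethoxy-2-(3-methylbut-2-en-1-yl)phenoxy]oxane F9. PPTS in EtOH at 40 °C, mild enough to spare the ortho-prenyl phenol, returns 6. F8 and F9 are racemic at the acetal carbon.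

## Further compounds

F1 | step 12 | 1,5-dimethoxy-3-(methoxymethoxy)-2-(3-methylbut-2-en-1-yl)benzene | COCOc1cc(OC)cc(OC)c1CC=C(C)C
F2 | step 12 | 1-[4,6-dimethoxy-2-(methoxymethoxy)-3-(3-methylbut-2-en-1-yl)phenyl]ethan-1-one | CC(=O)c1c(OC)cc(OC)c(CC=C(C)C)c1OCOC
F3 | step 12 | 4-methoxy-3-(propan-2-yloxy)benzaldehyde | COc1ccc(C=O)cc1OC(C)C
F4 | step 12 | (E)-1-[4,6-dimethoxy-2-(methoxymethoxy)-3-(3-methylbut-2-en-1-yl)phenyl]-3-[4-methoxy-3-(propan-2-yloxy)phenyl]prop-2-en-1-one | COCOc1c(CC=C(C)C)c(OC)cc(OC)c1C(=O)/C=C/c1ccc(OC)c(OC(C)C)c1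
F5 | step 12 | [4,6-dimethoxy-2-(methoxymethoxy)-3-(3-methylbut-2-en-1-yl)phenyl]{(2R,3S)-3-[4-methoxy-3-(propan-2-yloxy)phenyl]oxiran-2-yl}methanone | COCOc1c(CC=C(C)C)c(OC)cc(OC)c1C(=O)[C@@H]1O[C@H]1c1ccc(OC)c(OC(C)C)c1
F6 | step 10 | {[4-methoxy-3-(propan-2-yloxy)phenyl]methyl}dimethylsulfonium tetrafluoroborate | C[S+](C)Cc1ccc(OC)c(OC(C)C)c1.F[B-](F)(F)F
F7 | step 10 | (2R,3R)-3-(dimethoxymethyl)-4,6-dimethoxy-2-[4-methoxy-3-(propan-2-yloxy)phenyl]-7-(3-methylbut-2-en-1-yl)-2,3-dihydro-1-benzofuran (enantiomer of 20) | COC(OC)[C@H]1[C@H](c2ccc(OC)c(OC(C)C)c2)Oc2c(CC=C(C)C)c(OC)cc(OC)c12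
F8 | step 3 | 2-(3,5-dimethoxyphenoxy)oxane | COc1cc(OC)cc(OC2CCCCO2)c1
F9 | step 3 | 2-[3,5-dimethoxy-2-(3-methylbut-2-en-1-yl)phenoxy]oxane | COc1cc(OC)c(CC=C(C)C)c(OC2CCCCO2)c1
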